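The route rests on the bond between the ketone carbon and C1 of the chlorinated ring A. It exploits the free C2–OH of ring A, which sits ortho to C1. This oxygen first carries the ring-B acyl group as an aryl ester, and a photo-Fries rearrangement then shifts the acyl carbon from O to C1. One neutral, reagent-free operation thus creates the tetra-ortho-substituted diaryl ketone and unveils the phenol, while the C3 chlorine blocks the other ortho carbon. The precursor is the depside-like ester 2-chloro-3,5-dimethoxyphenyl 2-methoxy-4-(methoxymethoxy)-6-methylbenzoate, assembled from chlorinated 3,5-dimethoxyphenol and an acid derived from methyl orsellinate. The MOM group is removed in the same flask.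

Key step: step 5

Remark: the target (griseophenone A) has no stereocentre and its aryl–carbonyl bonds are taken to rotate freely at room temperature, so it is treated as achiral. Ring A is numbered from the ketone-bearing carbon C1 (C2 OH, C3 Cl, C4 OMe, C6 OMe), and ring B is the methyl-bearing ring.

Step 1
Reactants: 1 3,5-dimethoxyphenol
Product: 2 2-chloro-3,5-dimethoxyphenol
Conditions: SO2Cl2 (1.0 equiv), i-Bu2NH (10 mol%), toluene, 0 °C to rt
Reagents that add atoms: sulfuryl chloride, O=S(=O)(Cl)Cl
Why: Amine-catalysed ortho-selective electrophilic chlorination of a phenol, in which the amine-bound chlorinating species is held by a hydrogen bond to the phenol OH and should deliver chlorine to the two equivalent ortho carbons rather than to C4, while one equivalent of reagent limits polychlorination and any 4-chloro isomer is removed by chromatography.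

Step 2
Reactants: 3 methyl orsellinate (methyl 2,4-dihydroxy-6-methylbenzoate)
Product: 5 methyl 2-methoxy-4-(methoxymethoxy)-6-methylbenzoate, via 4-O-MOM methyl orsellinate 4 (not isolated)
Conditions: K2CO3, acetone; MOMCl (1.05 equiv), 0 °C to rt; then MeI (excess), reflux
Reagents that add atoms: chloromethyl methyl ether, COCCl; iodomethane, CI
Why: Sequential Williamson O-alkylation in one pot, in which the C2–OH is locked in a hydrogen bond to the ester carbonyl, so the limiting MOMCl should react only at the free C4–OH in the cold, after which excess MeI at reflux alkylates the remaining chelated phenol.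

Step 3
Reactants: 5 methyl 2-methoxy-4-(methoxymethoxy)-6-methylbenzoate
Product: 6 2-methoxy-4-(methoxymethoxy)-6-methylbenzoic acid
Conditions: KOH (excess), aq. DMSO, 90 °C; then 1 M HCl to pH 3–4, 0 °C
Reagents that add atoms: potassium hydroxide, [K+].[OH-]
Why: Saponification (BAc2) of a di-ortho-substituted benzoate needs poorly solvated hydroxide at elevated temperature, conditions to which the aryl methyl ether and the MOM acetal are inert, and cold, mild acidification should free the acid without acetal loss or protodecarboxylation.

Step 4
Reactants: 6 2-methoxy-4-(methoxymethoxy)-6-methylbenzoic acid; 2 2-chloro-3,5-dimethoxyphenol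
Product: 7 2-chloro-3,5-dimethoxyphenyl 2-methoxy-4-(methoxymethoxy)-6-methylbenzoate
Conditions: DCC (1.2 equiv), DMAP (cat.), CH2Cl2, 0 °C to rt
Reagents that add atoms: none
Why: Steglich esterification (DMAP-catalysed carbodiimide coupling) is the standard way to join di-ortho-substituted orsellinate-type acids to phenols in depside chemistry, and its neutral medium keeps the MOM acetal intact.

Step 5
Reactants: 7 2-chloro-3,5-dimethoxyphenyl 2-methoxy-4-(methoxymethoxy)-6-methylbenzoate
Product: 10 griseophenone A [(3-chloro-2-hydroxy-4,6-dimethoxyphenyl)(4-hydroxy-2-methoxy-6-methylphenyl)methanone], via ortho-acyl cyclohexadienone 8 (not isolated), via MOM-protected griseophenone A 9 (not isolated)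
Conditions: hν (300 nm), degassed MeOH (5 mM), rt; concentrate; then conc. HCl (cat.), MeOH, 50 °C
Reagents that add atoms: none
Why: This is a photo-Fries rearrangement of an aryl benzoate, used as the known reaction type: excitation of 7 breaks the acyl–O bond homolytically to a solvent-caged aroyl/aryloxyl radical pair, which recombines at the ring-A carbon ortho to oxygen to give dienone 8, and enolisation should give the hydrogen-bonded o-hydroxybenzophenone 9 with the new ketone–C1 bond. No ring is closed, and the only new stereocentre, the sp3 carbon of 8, forms racemic and is erased on tautomerisation, so only site selectivity is needed. Of the three spin-bearing carbons of the aryloxyl radical, the second ortho carbon bears chlorine, so recombination there cannot rearomatise by a proton shift and should revert, while the para carbon lies between two methoxy groups and is shielded from the bulky di-ortho-substituted aroyl radical, and cage recombination favours the nearest carbon anyway. The neutral, reagent-free medium spares the methoxy groups ortho to the new ketone, which Lewis-acid Fries conditions would cleave by chelation, and aroyl radicals do not lose CO at room temperature. Product 9 should protect itself by fast excited-state proton transfer along O–H···O=C, degassing prevents oxygen from trapping any photoenol of the ring-B methyl group, and the 300 nm window limits C–Cl homolysis. Catalytic HCl then transfers the MOM group to methanol in the same flask, leaving the ketone, the aryl chloride and the methyl ethers untouched.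

Compound list
1 | 3,5-dimethoxyphenol | COc1cc(O)cc(OC)c1 | starting material
2 | 2-chloro-3,5-dimethoxyphenol | COc1cc(O)c(Cl)c(OC)c1 | intermediate
3 | methyl orsellinate (methyl 2,4-dihydroxy-6-methylbenzoate) | COC(=O)c1c(C)cc(O)cc1O | starting material
4 | methyl 2-hydroxy-4-(methoxymethoxy)-6-methylbenzoate (4-O-MOM methyl orsellinate, not isolated) | COCOc1cc(C)c(C(=O)OC)c(O)c1 | intermediate
5 | methyl 2-methoxy-4-(methoxymethoxy)-6-methylbenzoate | COCOc1cc(C)c(C(=O)OC)c(OC)c1 | intermediate
6 | 2-methoxy-4-(methoxymethoxy)-6-methylbenzoic acid | COCOc1cc(C)c(C(=O)O)c(OC)c1 | intermediate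
7 | 2-chloro-3,5-dimethoxyphenyl 2-methoxy-4-(methoxymethoxy)-6-methylbenzoate | COCOc1cc(C)c(C(=O)Oc2cc(OC)cc(OC)c2Cl)c(OC)c1 | intermediate
8 | 2-chloro-3,5-dimethoxy-6-[2-methoxy-4-(methoxymethoxy)-6-methylbenzoyl]cyclohexa-2,4-dien-1-one (racemic, transient, not isolated) | COCOc1cc(C)c(C(=O)C2C(=O)C(Cl)=C(OC)C=C2OC)c(OC)c1 | intermediate
9 | (3-chloro-2-hydroxy-4,6-dimethoxyphenyl)[2-methoxy-4-(methoxymethoxy)-6-methylphenyl]methanone (MOM-protected griseophenone A, not isolated) | COCOc1cc(C)c(C(=O)c2c(O)c(Cl)c(OC)cc2OC)c(OC)c1 | intermediate
10 | griseophenone A, (3-chloro-2-hydroxy-4,6-dimethoxyphenyl)(4-hydroxy-2-methoxy-6-methylphenyl)methanone (achiral) | COc1cc(OC)c(C(=O)c2c(C)cc(O)cc2OC)c(O)c1Cl | target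

Total step count: 5
Longest linear sequence: 4 steps (3 → 5 → 6 → 7 → 10). Step 1 is the one-step side branch.

Steps most likely to fail

Step 5. The radical pair may escape the solvent cage, which returns the phenol. It may also recombine at the para carbon. Light may cleave the C–Cl bond, and the strongly absorbing product may stall conversion by acting as an inner filter. The fallback replaces the radical pair by a carbanion and sets out from 2. Amine-catalysed ortho-bromination (NBS, i-Pr2NH cat., CH2Cl2) at the only free ortho carbon should give 2-bromo-6-chloro-3,5-dimethoxyphenol F1. Steglich coupling of this phenol with 6 should give 2-bromo-6-chloro-3,5-dimethoxyphenyl 2-methoxy-4-(methoxymethoxy)-6-methylbenzoate F2. Bromine–lithium exchange (n-BuLi, THF, −95 °C) is favoured over intermolecular attack because the ester carbonyl is di-ortho-shielded. It then triggers an anionic Fries-type 1,3 O→C acyl shift that can end only at the former C–Br carbon. After aqueous work-up this comes back to the route at 9, which is then isolated and treated with HCl/MeOH as in the second stage of step 5.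

Step 1. Discrimination between ortho and para attack on the very electron-rich ring may be poor, and over-chlorination may occur. The fallback fixes the site by directed metalation and sets out from 1. O-carbamoylation (ClCONEt2, K2CO3, MeCN, reflux) should give 3,5-dimethoxyphenyl diethylcarbamate F3. Directed ortho-metalation (s-BuLi, TMEDA, THF, −78 °C) at the carbon between the carbamate and a methoxy group, with a C2Cl6 quench in the cold, should give 2-chloro-3,5-dimethoxyphenyl diethylcarbamate F4. Hydrolysis (KOH, aq. EtOH, reflux) comes back to the route at 2.

Step 4. An O-to-N acyl shift in the activated acid may outrun attack of the weakly nucleophilic, ortho-chlorinated phenol on the di-ortho-shielded carbonyl. The fallback replaces the dehydrative coupling by acylation of a preformed phenoxide with a discrete, small acyl halide and sets out from 6. Neutral chlorination with 1-chloro-N,N,2-trimethylprop-1-en-1-amine (CH2Cl2, 0 °C) should give 2-methoxy-4-(methoxymethoxy)-6-methylbenzoyl chloride F5 without acid that would harm the acetal. Phenol 2 is converted separately (NaH, THF, 0 °C) into sodium 2-chloro-3,5-dimethoxyphenolate F6. Combining the two comes back to the route at 7.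

Further compounds
F1 | step 5 | 2-bromo-6-chloro-3,5-dimethoxyphenol | COc1cc(OC)c(Br)c(O)c1Cl
F2 | step 5 | 2-bromo-6-chloro-3,5-dimethoxyphenyl 2-methoxy-4-(methoxymethoxy)-6-methylbenzoate | COCOc1cc(C)c(C(=O)Oc2c(Br)c(OC)cc(OC)c2Cl)c(OC)c1
F3 | step 1 | 3,5-dimethoxyphenyl diethylcarbamate | CCN(CC)C(=O)Oc1cc(OC)cc(OC)c1
F4 | step 1 | 2-chloro-3,5-dimethoxyphenyl diethylcarbamate | CCN(CC)C(=O)Oc1cc(OC)cc(OC)c1Cl
F5 | step 4 | 2-methoxy-4-(methoxymethoxy)-6-methylbenzoyl chloride | COCOc1cc(C)c(C(=O)Cl)c(OC)c1
F6 | step 4 | sodium 2-chloro-3,5-dimethoxyphenolate | COc1cc([O-])c(Cl)c(OC)c1.[Na+]
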